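## The problem

Tomentodiplacone B (13) is a (2S)-flavanone: the phloroglucinol-type ring A is fused to the heterocyclic ring C, the 4-hydroxy-3-methoxyphenyl ring B sits on C2, and C6 carries a ten-carbon chain. C2 is the only stereocentre, so no other centre can control or correct it. It is also fragile, because base opens ring C by retro-oxa-Michael reaction to the achiral chalcone, and the free 4'-hydroxyl offers a second racemisation path through a quinone methide. The chain must be placed on C6 and not on C8; these two open positions of ring A are electronically almost alike and differ mainly in that C6 lies next to the 5-hydroxyl, which is hydrogen-bonded to the C4 carbonyl. The chain holds an E-trisubstituted C2''=C3'' alkene, a doubly allylic C4'' methylene, an E-disubstituted C5''=C6'' alkene and the tertiary carbinol C7''. These groups exclude rough treatment: acid ionises the tertiary allylic alcohol and cyclises an ortho-geranylphenol onto O5 or O7, strong base or metal hydrides can move the skipped diene into conjugation, and hydrogenolysis is ruled out by the alkenes. The decisive feature is the C5''=C6''–C7''(OH)(CH3)2 terminus, which is the pattern left when singlet oxygen undergoes an ene reaction with a C6''=C7'' prenyl terminus, bonding at C7'' and taking hydrogen from C5''. Read this way, 13 is 6-geranylhomoeriodictyol plus one oxygen atom, and the carbon skeleton reduces to a geranyl group on a flavanone that can be bought with C2 in place.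

## Retrosynthesis

**13 ⇒ 12.** The three aryl O–acetyl bonds of triacetate 12 are cut. Acetates are preferred here to silyl, benzyl or acetal groups because they make both arenes electron-poor towards singlet oxygen and come off by near-neutral solvolysis, without acid or hydrogen. 12 is no simpler in skeleton; the forward step must only free three phenols without disturbing C2.

**12 ⇒ 11.** The C7''–OH group is traced back to the hydroperoxide 11 by adding one oxygen (O–O bond). The forward reduction is trivial; the disconnection matters because it identifies 11 as the direct product of an ene reaction.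

**11 ⇒ 10.** The C7''–O bond is cut and the alkene is returned from C5''=C6'' to C6''=C7''. This gives 10, the triacetate of 6-geranylhomoeriodictyol, whose chain is an unfunctionalised geranyl group. The neighbouring cuts (C6–C1'' with the oxidised chain already complete, or a cut inside the chain) each need a separately made, sensitive C10 fragment. This cut removes the only heteroatom of the chain and both of its sensitive features at once. The forward reaction must attack the distal alkene and not C2''=C3'', and must abstract hydrogen from C5'' and not from a methyl group. The substrate helps with the first; the second is only partly controllable, so a regioisomeric co-product has to be separated.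

**10 ⇒ 9 ⇒ 8.** The acyl C–O bonds of 10 are cut to the free triol 9 (the natural flavanone 3'-O-methyldiplacone), and 9 is traced to the 7,4'-bis-silyl ether 8. The exchange costs two steps but is deliberate. The steps that functionalise C6 need an electron-rich ring A with a free 5-hydroxyl, which silyl ethers allow. The oxidation needs the opposite, which acetates provide. Taking 8 directly into the photooxygenation would be shorter, but it leaves a free phenolic hydroxyl ortho to the chain, beside the inner alkene.

**8 ⇒ 7 + 4.** The C6–C1'' bond is cut to aryl iodide 7 and geranyltributylstannane 4 (Stille coupling). Friedel–Crafts geranylation would give C6/C8/O mixtures under acid, and Suzuki-type allylation needs aqueous base that endangers C2; the Stille coupling is neutral. The cut is convergent and separates the intact flavanone from a C10 unit one step from commerce. The forward reaction must couple at a carbon flanked by two oxygen substituents, at the primary allyl terminus, with the E geometry kept.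

**7 ⇒ 6 ⇒ 5.** The C6–I bond is cut, then the two O–Si bonds. Regiochemistry is the whole question: in 5-hydroxy-7-O-substituted flavonoids the free, chelated 5-hydroxyl directs electrophiles to its ortho position C6. O4' must be capped so that ring B is not iodinated and the quinone methide path is closed. 5 is (2S)-homoeriodictyol, which supplies rings A, B and C and the stereocentre.

**4 ⇒ 1 + 2.** The C1–Sn bond is cut to geranyl bromide 2 and the stannyl anion 3, made in the flask from tributyltin chloride 1. The forward step must substitute at C1 without allylic transposition.

## Roads not taken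

**Alternative 1:** Ring A is cut at four bonds (C8–C8a, C5–C6, C7–C8, C4a–C5) to the diazoacetyl dihydropyranone A2 and the chain-bearing siloxyalkyne A3. In the forward sense a photochemical Wolff rearrangement, [2+2] addition of the alkyne, four-electron ring opening and six-electron closure (Danheiser benzannulation) would give A1.
- Merits: regiochemistry on ring A is fixed by construction. The chain necessarily lies between the free 5-hydroxyl and the silylated O7, and O5 and O7 emerge differentiated.
- Weak points: both partners are long to make. A2 needs its own asymmetric construction of C2 and a diazoketone on an enol-ether carbon. A3 needs the whole oxidised chain plus an ynol ether. The cascade exposes the skipped diene and a stereocentre in a vinylogous ester to ultraviolet light and heat. Three different silyl groups remain to be removed.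
- Comparison: this road is better than the chosen one in regiochemical certainty, since the chosen plan depends on a directing effect in step 3. Against that, the chosen plan buys ring A and C2 and needs nine steps in all.

**Alternative 2:** The C2–C1' bond is cut to the 6-substituted chromone A5 and the arylboronic acid A6. A chiral diene complex of monovalent rhodium, made from [RhCl(C2H4)2]2, would add the aryl group to C2 and set the 2S centre, giving A4.
- Merits: C2 is made by the catalyst and not merely preserved. Either enantiomer is accessible, and the result does not depend on the optical purity of a natural starting material. In this respect it is better than the chosen plan.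
- Weak points: a 5,7-dialkoxychromone is an electron-rich vinylogous ester with a peri substituent and a poor acceptor. Ring opening by β-elimination of the phenoxide after the addition is a known leak. A5 still has to solve the C6-versus-C8 problem and carry the complete oxidised chain. Three aryl methoxymethyl ethers and a silyl ether must finally be removed with acid beside a tertiary allylic alcohol and an ortho-geranylphenol.
- Comparison: the chosen plan answers with a stereocentre that is bought and only has to be kept under near-neutral conditions, no acidic deprotection, and a far shorter sequence.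

**Alternative 3:** The C6–C1'' bond is cut with the chain already oxidised. Iodide 7 (the same intermediate as in the chosen route) would be coupled with the (2E,5E)-stannane A8 by Pd(PPh3)4 to give A7, and desilylation would finish.
- Merits: four steps from 5 in the longest line, no protecting-group exchange, no oxygenation on advanced material, and no late loss of material to a regioisomeric hydroperoxide. In linear length and in where the wasteful step falls, this road is as good as or better than the chosen one.
- Weak points: A8 is not commercial. Making it requires the same tertiary allylic alcohol and E-alkene, most directly by the same photooxygenation on a simple geranyl ester followed by several functional-group steps, so the total count is not lower. The hindered coupling then has to be run with a precious stannane that carries a free tertiary allylic alcohol and a skipped diene, at a temperature where palladium hydrides can isomerise it.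
- Comparison: the chosen plan sets against it a coupling partner made in one step and a robust hydrocarbon allyl group in the difficult coupling. It also passes through 9, a natural product that serves as a checkpoint for regiochemistry and optical purity.

Key step: step 7

Remark on the chemistry: commercial (2S)-homoeriodictyol (5) is assumed to be of high enantiomeric purity. C2 is never rebuilt, so the optical purity of 13 cannot exceed that of 5, and chiral HPLC at 5, 9 and 13 is part of the plan.

## Route

Step 1
Reactants: 1 tributyltin chloride; 2 geranyl bromide [(2E)-1-bromo-3,7-dimethylocta-2,6-diene]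
Product: 4 geranyltributylstannane [tributyl((2E)-3,7-dimethylocta-2,6-dien-1-yl)stannane], via tributylstannyllithium 3 (not isolated)
Conditions: Li (2.2 equiv), THF, 0 °C; then 2, THF, −78 °C to rt
Reagents that add atoms: none
Why: Reductive metalation of the tin chloride by lithium gives the stannyl anion, which displaces the primary allylic bromide by SN2 substitution at C1 at low temperature, so the E-trisubstituted alkene is carried over unchanged; this is the standard preparation of allylic tributylstannanes from stannyllithium reagents.

Step 2
Reactants: 5 (2S)-homoeriodictyol [(2S)-5,7-dihydroxy-2-(4-hydroxy-3-methoxyphenyl)chroman-4-one]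
Product: 6 (2S)-7,4'-bis-O-(tert-butyldimethylsilyl)homoeriodictyol (5-OH free)
Conditions: TBSCl (2.4 equiv), imidazole, DMF, 0 °C to rt
Reagents that add atoms: tert-butyldimethylsilyl chloride, CC(C)(C)[Si](C)(C)Cl
Why: Phenol silylation with imidazole as base: the 7- and 4'-hydroxyls react, whereas the 5-hydroxyl is held in its hydrogen bond to the C4 carbonyl and stays free. Capping O4' closes the quinone methide path for racemisation of C2, and imidazole is too weak a base to open ring C.

Step 3
Reactants: 6 (2S)-7,4'-bis-O-(tert-butyldimethylsilyl)homoeriodictyol
Product: 7 (2S)-6-iodo-7,4'-bis-O-(tert-butyldimethylsilyl)homoeriodictyol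
Conditions: NIS (1.05 equiv), CH2Cl2, 0 °C to rt, dark
Reagents that add atoms: N-iodosuccinimide, O=C1CCC(=O)N1I
Why: Electrophilic aromatic iodination under neutral conditions: in 5-hydroxy-7-O-substituted flavonoids the free, chelated 5-hydroxyl steers the iodonium to its ortho position C6 rather than C8, and one equivalent of reagent limits double iodination. Ring B has no free phenol and, like the silyl ethers, should not react in the absence of acid.

Step 4
Reactants: 7 (2S)-6-iodo-7,4'-bis-O-(tert-butyldimethylsilyl)homoeriodictyol; 4 geranyltributylstannane
Product: 8 (2S)-6-geranyl-7,4'-bis-O-(tert-butyldimethylsilyl)homoeriodictyol [6-((2E)-3,7-dimethylocta-2,6-dien-1-yl)]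
Conditions: Pd(PPh3)4 (10 mol %), toluene, 100 °C, degassed
Reagents that add atoms: none
Why: Stille cross-coupling: oxidative addition of zerovalent palladium into the C6–I bond, transfer of the allyl group from tin and reductive elimination at the unhindered primary allyl terminus form the linear C6–C1'' bond, and the E geometry of C2''=C3'' should persist because the syn form of the allyl ligand is the stable one. The base-free medium leaves the silyl ethers, the chelated phenol and C2 untouched.

Step 5
Reactants: 8 (2S)-6-geranyl-7,4'-bis-O-(tert-butyldimethylsilyl)homoeriodictyol
Product: 9 (2S)-6-geranylhomoeriodictyol (3'-O-methyldiplacone)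
Conditions: HF·pyridine, pyridine, THF, 0 °C to rt
Reagents that add atoms: none
Why: Fluoride-induced cleavage of aryl silyl ethers; the pyridine-buffered medium keeps the freed phenols protonated, so neither the chalcone nor the quinone methide path to racemisation opens, and it is too weakly acidic to cyclise the ortho-geranylphenol. The product is a natural flavanone and serves as a checkpoint for regiochemistry and optical purity.

Step 6
Reactants: 9 (2S)-6-geranylhomoeriodictyol
Product: 10 (2S)-6-geranylhomoeriodictyol 5,7,4'-triacetate
Conditions: Ac2O, pyridine, DMAP (cat.), CH2Cl2, 0 °C to rt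
Reagents that add atoms: acetic anhydride, CC(=O)OC(C)=O
Why: O-Acylation of phenols with nucleophilic catalysis by DMAP, which is needed for the chelated and doubly flanked 5-hydroxyl. The 4'-hydroxyl is acylated first, and pyridine at or below room temperature is not basic enough to open ring C.

Step 7
Reactants: 10 (2S)-6-geranylhomoeriodictyol 5,7,4'-triacetate
Product: 11 (2S)-tomentodiplacone B 7''-hydroperoxide 5,7,4'-triacetate [6-((2E,5E)-7-hydroperoxy-3,7-dimethylocta-2,5-dien-1-yl)]
Conditions: O2, tetraphenylporphyrin (cat.), CH2Cl2, 0 °C, white LED (visible light only); stopped at partial conversion, 10 recovered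
Reagents that add atoms: dioxygen, O=O
Why: Schenck ene reaction: energy transfer from triplet tetraphenylporphyrin gives singlet oxygen, which approaches the electron-rich trisubstituted C6''=C7'' alkene through a perepoxide-like transition structure, takes an allylic hydrogen from C5'' and forms the C7''–O bond on the same face while the double bond shifts to C5''=C6''. The closest known reaction type is the photooxygenation of prenyl (2-methylalk-2-ene) termini of terpenoids such as citronellol or geranyl esters to tertiary allylic hydroperoxides. No ring closes and no stereocentre is created, since C7'' carries two methyl groups; the only new stereochemical element is the C5''=C6'' geometry, which should be E because the C4'' substituent turns away from C7'' when the C5''–H bond aligns with the π system. Two selectivities are needed. Site selectivity for the distal alkene rests on the substrate: C2''=C3'' is wedged between the 5- and 7-acetoxy groups of an electron-poor arene, which screens it and lowers its reactivity, and acetylation removes both the ortho-hydroxyl that could steer singlet oxygen to it and the phenols that would quench the oxidant. Regioselectivity of hydrogen abstraction is only partly secured: the cis effect confines abstraction to the crowded side of the alkene, that is to C5''H2 and the cis methyl group, so the isopropenyl secondary hydroperoxide is an expected co-product in comparable amount and is removed by chromatography. Stopping at partial conversion and recycling 10 limits double oxygenation.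

Step 8
Reactants: 11 (2S)-tomentodiplacone B 7''-hydroperoxide 5,7,4'-triacetate
Product: 12 (2S)-tomentodiplacone B 5,7,4'-triacetate
Conditions: PPh3 (1.1 equiv), CH2Cl2, 0 °C
Reagents that add atoms: none
Why: Reduction of a hydroperoxide to the alcohol by oxygen-atom transfer to the phosphine is fast at 0 °C and touches neither the acetates, the ketone nor the alkenes; no stereocentre is involved.

Step 9
Reactants: 12 (2S)-tomentodiplacone B 5,7,4'-triacetate
Product: 13 (2S)-tomentodiplacone B
Conditions: NH4OAc (excess), MeOH–H2O (4:1), rt
Reagents that add atoms: none
Why: Solvolysis of aryl acetates promoted by ammonium acetate in aqueous methanol is selective for phenolic esters and runs close to neutrality, so the tertiary allylic alcohol, the skipped diene and the C2 stereocentre should survive. The activated 7- and 4'-acetates should go first and the hindered 5-acetate last.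

## Compound list

1 | tributyltin chloride | CCCC[Sn](Cl)(CCCC)CCCC | starting material
2 | geranyl bromide, (2E)-1-bromo-3,7-dimethylocta-2,6-diene | CC(C)=CCC/C(C)=C/CBr | starting material
3 | tributylstannyllithium | [Li][Sn](CCCC)(CCCC)CCCC | intermediate
4 | geranyltributylstannane, tributyl((2E)-3,7-dimethylocta-2,6-dien-1-yl)stannane | CC(C)=CCC/C(C)=C/C[Sn](CCCC)(CCCC)CCCC | intermediate
5 | (2S)-homoeriodictyol, (2S)-5,7-dihydroxy-2-(4-hydroxy-3-methoxyphenyl)chroman-4-one | COc1cc([C@@H]2CC(=O)c3c(O)cc(O)cc3O2)ccc1O | starting material
6 | (2S)-7,4'-bis-O-(tert-butyldimethylsilyl)homoeriodictyol | COc1cc([C@@H]2CC(=O)c3c(cc(O[Si](C)(C)C(C)(C)C)cc3O)O2)ccc1O[Si](C)(C)C(C)(C)C | intermediate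
7 | (2S)-6-iodo-7,4'-bis-O-(tert-butyldimethylsilyl)homoeriodictyol | COc1cc([C@@H]2CC(=O)c3c(cc(O[Si](C)(C)C(C)(C)C)c(I)c3O)O2)ccc1O[Si](C)(C)C(C)(C)C | intermediate
8 | (2S)-6-geranyl-7,4'-bis-O-(tert-butyldimethylsilyl)homoeriodictyol | COc1cc([C@@H]2CC(=O)c3c(cc(O[Si](C)(C)C(C)(C)C)c(C/C=C(\C)CCC=C(C)C)c3O)O2)ccc1O[Si](C)(C)C(C)(C)C | intermediate
9 | (2S)-6-geranylhomoeriodictyol (3'-O-methyldiplacone) | COc1cc([C@@H]2CC(=O)c3c(cc(O)c(C/C=C(\C)CCC=C(C)C)c3O)O2)ccc1O | intermediate
10 | (2S)-6-geranylhomoeriodictyol 5,7,4'-triacetate | COc1cc([C@@H]2CC(=O)c3c(cc(OC(C)=O)c(C/C=C(\C)CCC=C(C)C)c3OC(C)=O)O2)ccc1OC(C)=O | intermediate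
11 | (2S)-tomentodiplacone B 7''-hydroperoxide 5,7,4'-triacetate | COc1cc([C@@H]2CC(=O)c3c(cc(OC(C)=O)c(C/C=C(\C)C/C=C/C(C)(C)OO)c3OC(C)=O)O2)ccc1OC(C)=O | intermediate
12 | (2S)-tomentodiplacone B 5,7,4'-triacetate | COc1cc([C@@H]2CC(=O)c3c(cc(OC(C)=O)c(C/C=C(\C)C/C=C/C(C)(C)O)c3OC(C)=O)O2)ccc1OC(C)=O | intermediate
13 | (2S)-tomentodiplacone B | COc1cc([C@@H]2CC(=O)c3c(cc(O)c(C/C=C(\C)C/C=C/C(C)(C)O)c3O)O2)ccc1O | target

## Step count and risks

Total: 9 steps. Longest linear sequence: 8 steps (5 to 13, steps 2–9); stannane 4 is made in one step off the main line.

**Step 7 (key step).**
- Most likely to go wrong: hydrogen abstraction from the cis methyl group instead of C5'', because the cis effect does not distinguish the two allylic positions on the crowded side of the alkene. Attack at C2''=C3'' and double oxygenation at high conversion would add to the loss.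
- Fallback: it sets out from 10 and replaces singlet oxygen by electrophilic selenium. Hydroxyselenation (N-(phenylseleno)phthalimide, water, catalytic camphorsulfonic acid, CH2Cl2) should place selenium on C6'' and hydroxyl on the tertiary C7'' of the more accessible terminal alkene. Water intercepts the seleniranium ion before the inner alkene can. This gives the β-hydroxy selenide of the triacetate F1. Oxidation with H2O2 buffered by pyridine and syn-elimination of the selenoxide can only run towards C5'', since C7'' has no hydrogen. This gives the E-alkene, and the fallback returns to the route at 12 without passing through 11.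

**Step 4.**
- Most likely to go wrong: slow coupling at the arylpalladium centre flanked by a bulky silyl ether and a free hydroxyl. This would let protodeiodination and syn/anti isomerisation of the allyl ligand (erosion of the E geometry) compete.
- Fallback: it sets out from 7 and moves the protecting-group exchange ahead of the coupling. Desilylation with buffered HF·pyridine gives (2S)-6-iodohomoeriodictyol F2. Acetylation (Ac2O, pyridine, DMAP) gives the iodo triacetate F3, an electron-poorer, less hindered iodide without an acidic proton. Stille coupling of F3 with 4 (Pd(PPh3)4, toluene) returns to the route at 10.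
- If loss of alkene geometry rather than slow coupling proves to be the fault, the tin-free sequence described under step 3 applies.

**Step 3.**
- Most likely to go wrong: incomplete discrimination between C6 and C8, or double iodination, because the two positions are electronically similar and the selectivity rests on the directing effect of the chelated hydroxyl alone.
- Fallback: it sets out from 5 and delivers the chain from O5, so that proximity fixes the position. Selective acetylation of the two unchelated phenols (Ac2O, pyridine, 0 °C) gives (2S)-homoeriodictyol 7,4'-diacetate F4. Mitsunobu etherification of the 5-hydroxyl with geraniol (PPh3, diisopropyl azodicarboxylate, THF) gives the 5-O-geranyl ether F5. A [1,3] O-to-C shift on Florisil (magnesium silicate, MgSiO3) in toluene moves the geranyl group to the ortho carbon C6 and gives (2S)-6-geranylhomoeriodictyol 7,4'-diacetate F6. Acetylation of the 5-hydroxyl returns to the route at 10, bypassing 6 to 9 and the tin chemistry.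

**Step 9.**
- Most likely to go wrong: slow cleavage of the hindered 5-acetate, which would invite longer exposure or stronger base and with it partial racemisation of C2 through ring opening.
- Fallback: it sets out from 8 and avoids acyl protection altogether. Photooxygenation of 8 under the conditions of step 7 (silyl ethers inert, 5-hydroxyl chelated) gives the bis-silyl hydroperoxide F7. PPh3 reduces it to (2S)-7,4'-bis-O-(tert-butyldimethylsilyl)tomentodiplacone B F8, the same compound as A7. Buffered HF·pyridine, as in step 5, returns to the route at 13.
- The price of this fallback is a free phenolic hydroxyl next to the inner alkene during the oxidation, which is why it is not the first choice.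

## Further compounds

F1 | step 7 | (2S)-6-((2E)-7-hydroxy-3,7-dimethyl-6-(phenylselanyl)oct-2-en-1-yl)homoeriodictyol 5,7,4'-triacetate (both C6'' epimers) | COc1cc([C@@H]2CC(=O)c3c(cc(OC(C)=O)c(C/C=C(\C)CCC([Se]c4ccccc4)C(C)(C)O)c3OC(C)=O)O2)ccc1OC(C)=O
F2 | step 4 | (2S)-6-iodohomoeriodictyol | COc1cc([C@@H]2CC(=O)c3c(cc(O)c(I)c3O)O2)ccc1O
F3 | step 4 | (2S)-6-iodohomoeriodictyol 5,7,4'-triacetate | COc1cc([C@@H]2CC(=O)c3c(cc(OC(C)=O)c(I)c3OC(C)=O)O2)ccc1OC(C)=O
F4 | step 3 | (2S)-homoeriodictyol 7,4'-diacetate | COc1cc([C@@H]2CC(=O)c3c(cc(OC(C)=O)cc3O)O2)ccc1OC(C)=O
F5 | step 3 | (2S)-5-O-geranylhomoeriodictyol 7,4'-diacetate | COc1cc([C@@H]2CC(=O)c3c(cc(OC(C)=O)cc3OC/C=C(\C)CCC=C(C)C)O2)ccc1OC(C)=O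
F6 | step 3 | (2S)-6-geranylhomoeriodictyol 7,4'-diacetate | COc1cc([C@@H]2CC(=O)c3c(cc(OC(C)=O)c(C/C=C(\C)CCC=C(C)C)c3O)O2)ccc1OC(C)=O
F7 | step 9 | (2S)-7,4'-bis-O-(tert-butyldimethylsilyl)tomentodiplacone B 7''-hydroperoxide | COc1cc([C@@H]2CC(=O)c3c(cc(O[Si](C)(C)C(C)(C)C)c(C/C=C(\C)C/C=C/C(C)(C)OO)c3O)O2)ccc1O[Si](C)(C)C(C)(C)C
F8 | step 9 | (2S)-7,4'-bis-O-(tert-butyldimethylsilyl)tomentodiplacone B | COc1cc([C@@H]2CC(=O)c3c(cc(O[Si](C)(C)C(C)(C)C)c(C/C=C(\C)C/C=C/C(C)(C)O)c3O)O2)ccc1O[Si](C)(C)C(C)(C)C
A1 | alternative 1 | (2S)-7-O-triisopropylsilyl-4'-O-(tert-butyldimethylsilyl)-7''-O-triethylsilyl-tomentodiplacone B | COc1cc([C@@H]2CC(=O)c3c(cc(O[Si](C(C)C)(C(C)C)C(C)C)c(C/C=C(\C)C/C=C/C(C)(C)O[Si](CC)(CC)CC)c3O)O2)ccc1O[Si](C)(C)C(C)(C)C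
A2 | alternative 1 | (2S)-6-(2-diazoacetyl)-2-(4-(tert-butyldimethylsilyloxy)-3-methoxyphenyl)-2,3-dihydro-4H-pyran-4-one | COc1cc([C@@H]2CC(=O)C=C(C(=O)C=[N+]=[N-])O2)ccc1O[Si](C)(C)C(C)(C)C
A3 | alternative 1 | ((4E,7E)-5,9-dimethyl-9-(triethylsilyloxy)deca-4,7-dien-1-yn-1-yl)oxy-triisopropylsilane | CC(C)[Si](OC#CC/C=C(\C)C/C=C/C(C)(C)O[Si](CC)(CC)CC)(C(C)C)C(C)C
A4 | alternative 2 | (2S)-5,7,4'-tris-O-(methoxymethyl)-7''-O-triethylsilyl-tomentodiplacone B | COc1cc([C@@H]2CC(=O)c3c(cc(OCOC)c(C/C=C(\C)C/C=C/C(C)(C)O[Si](CC)(CC)CC)c3OCOC)O2)ccc1OCOC
A5 | alternative 2 | 5,7-bis(methoxymethoxy)-6-((2E,5E)-3,7-dimethyl-7-(triethylsilyloxy)octa-2,5-dien-1-yl)-4H-chromen-4-one | O=c1ccoc2cc(OCOC)c(C/C=C(\C)C/C=C/C(C)(C)O[Si](CC)(CC)CC)c(OCOC)c12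
A6 | alternative 2 | (3-methoxy-4-(methoxymethoxy)phenyl)boronic acid | COCOc1ccc(B(O)O)cc1OC
A7 | alternative 3 | (2S)-7,4'-bis-O-(tert-butyldimethylsilyl)tomentodiplacone B | COc1cc([C@@H]2CC(=O)c3c(cc(O[Si](C)(C)C(C)(C)C)c(C/C=C(\C)C/C=C/C(C)(C)O)c3O)O2)ccc1O[Si](C)(C)C(C)(C)C
A8 | alternative 3 | (3E,6E)-2,6-dimethyl-8-(tributylstannyl)octa-3,6-dien-2-ol | CCCC[Sn](CCCC)(CCCC)C/C=C(\C)C/C=C/C(C)(C)O
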